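**Plan**

- Retrosynthesis: the two malonate C–O bonds are cut first (malonyl dichloride plus two molecules of labda-7,13E-dien-15-ol). Next come C11–C12 (drimenyl Grignard reagent plus a prenol-derived C5 allylic chloride), the C9–C11 unit (methylenation and hydroboration of a C9 ketone), the C1 oxygen, and last C3–C4 of ring A.
- Enabling feature: ring B of each half (C5 to C10, with the methyl-bearing C8 in the C7=C8 olefin, a carbonyl site at C9, quaternary C10, and C5 carrying C4) is the carbon pattern of (R)-carvone. Its isopropenyl group is the gem-dimethyl carbon C4 in masked form.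
- Forward: ring B comes from carvone, and C10 receives its methyl group and an acryloyl arm. Ring A is closed by radical C3–C4 bond formation, C1 is deoxygenated, C11 is added at C9, and the side chain is joined at C11–C12. The two halves are then tied through the malonate.
- Stereochemistry: C5 comes from (R)-carvone, C10 from aldol addition anti to the isopropenyl group, and C9 from α-face hydroboration opposite the axial C10 methyl. The 13E olefin comes from E-selective allylic oxidation of the prenyl ether and is kept through an SN2 coupling.

Key step: step 4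

Remark: the SMILES is read as the malonate diester of two identical (5S,9S,10S,13E)-labda-7,13-dien-15-ol units, so one alcohol is made and esterified twice. Labdane numbering is used for all bicyclic compounds. The C6 epimers of 4 and the carbinol epimers of 7 are carried as mixtures because both centres are erased in the following step. LiN(i-Pr)2 is taken as a commercial solution.

**Route**

Step 1
Reactants: 1 (R)-(−)-carvone; 2 iodomethane
Product: 4 (5R)-6-methylcarvone (C6 epimer mixture), via carvone lithium dienolate 3 (not isolated)
Conditions: LiN(i-Pr)2, THF, −78 °C; MeI, −78 → 0 °C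
Reagents that add atoms: iodomethane (2), CI
Why: Kinetic deprotonation of the enone at the α′ carbon gives the cross-conjugated lithium dienolate, which is C-methylated (enolate alkylation); the epimer composition at C6 does not matter because this carbon is enolised again in step 2.

Step 2
Reactants: 4 (5R)-6-methylcarvone; 5 acrolein
Product: 7 (5S,6R)-6-(1-hydroxyprop-2-en-1-yl)-2,6-dimethyl-5-(prop-1-en-2-yl)cyclohex-2-en-1-one (carbinol epimer mixture), via lithium enolate 6 (not isolated)
Conditions: LiN(i-Pr)2, THF, −78 °C; acrolein, −78 °C; AcOH quench at −78 °C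
Reagents that add atoms: acrolein (5), C=CC=O
Why: The tetrasubstituted lithium enolate undergoes kinetic aldol 1,2-addition to acrolein from the face opposite the C5 isopropenyl group, as in the known anti alkylations of this enolate, so the new quaternary carbon (future C10) carries the hydroxyallyl arm trans and the methyl group cis to isopropenyl; the cold acidic quench prevents retro-aldol.

Step 3
Reactants: 7 aldol adduct
Product: 8 (5S,6R)-2,6-dimethyl-6-(prop-2-enoyl)-5-(prop-1-en-2-yl)cyclohex-2-en-1-one (6-acryloyl-6-methylcarvone, acryloyl trans to isopropenyl)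
Conditions: Dess–Martin periodinane, CH2Cl2, 0 °C → rt; used without delay
Reagents that add atoms: none
Why: Dess–Martin oxidation converts the secondary allylic alcohol to the vinyl ketone under near-neutral conditions that leave the three olefins alone, and the adjacent quaternary carbon cannot epimerise.

Step 4
Reactants: 8 6-acryloyl-6-methylcarvone
Product: 9 (4aS,8aR)-2,5,5,8a-tetramethyl-4a,5,6,7-tetrahydro-4H-naphthalene-1,8-dione (trans-fused 4,4,8,10-tetramethyl-Δ7-octalin-1,9-dione in labdane numbering)
Conditions: Fe(acac)3, PhSiH3, EtOH/(CH2OH)2, high dilution, rt → 60 °C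
Reagents that add atoms: none
Why: An iron hydride formed from Fe(acac)3 and PhSiH3 in ethanol transfers a hydrogen atom to the terminal carbon of the isopropenyl group, the tertiary C4 radical adds to the unsubstituted β-carbon (C3) of the vinyl ketone, and the resulting C2 α-keto radical is reduced by divalent iron to the enolate and protonated by the solvent, which returns trivalent iron. The closest known reaction type is the iron-catalysed hydrogen-atom-transfer reductive olefin coupling (a Giese-type radical conjugate addition), run here intramolecularly onto an enone. Ring A (C4, C3, C2, C1, C10, C5) closes 6-endo-trig. No stereocentre is created: C4 becomes the achiral gem-dimethyl quaternary carbon, C5 (from carvone) and C10 (from step 2) are untouched, and because the two reacting arms are trans on ring B they can only be joined as the trans-decalin. The step needs hydrogen-atom transfer to the isopropenyl group in preference to the two electron-poor olefins and 6-endo in preference to 5-exo closure; both follow from polarity matching, since the hydride donates to the only electron-rich 1,1-disubstituted alkene and the nucleophilic tertiary radical attacks the electrophilic terminal carbon, whereas 5-exo attack at the α-carbon would give an unstabilised primary radical.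

Step 5
Reactants: 9 trans-octalin-1,9-dione
Product: 10 C1 mono-tosylhydrazone of 9
Conditions: TsNHNH2, EtOH, cat. AcOH, 50 °C
Reagents that add atoms: p-toluenesulfonyl hydrazide, Cc1ccc(cc1)S(=O)(=O)NN
Why: Hydrazone condensation takes place at the saturated C1 ketone, which is much more electrophilic than the conjugated, doubly flanked C9 enone carbonyl (chemoselective tosylhydrazone formation).

Step 6
Reactants: 10 C1 tosylhydrazone
Product: 13 (4aS,8aS)-2,5,5,8a-tetramethyl-4a,5,6,7,8,8a-hexahydronaphthalen-1(4H)-one (11-nordrim-7-en-9-one), via N-boryl tosylhydrazide 11 (not isolated), via C1 alkyldiazene 12 (not isolated)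
Conditions: catecholborane, CHCl3, 0 °C → rt; NaOAc·3H2O, reflux
Reagents that add atoms: none
Why: This is the catecholborane variant of the tosylhydrazone (Caglioti) deoxygenation: the C=N bond is hydroborated, acetate triggers loss of sulfinate to the diazene, and nitrogen extrusion leaves the C1 methylene, while the s-trans cyclic enone is not reduced by catecholborane at this temperature.

Step 7
Reactants: 13 11-nordrim-7-en-9-one; 14 methyltriphenylphosphonium bromide
Product: 16 drima-7,9(11)-diene, via methylenetriphenylphosphorane 15 (not isolated)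
Conditions: Ph3PCH3Br, KOt-Bu, toluene, 90 °C
Reagents that add atoms: methyltriphenylphosphonium bromide (14), C[P+](c1ccccc1)(c1ccccc1)c1ccccc1.[Br-]
Why: Wittig methylenation with the salt-free ylide at elevated temperature converts the hindered C9 ketone, which has no α-hydrogen on the C10 side, into the exocyclic diene; no stereocentre is involved.

Step 8
Reactants: 16 drima-7,9(11)-diene
Product: 18 drimenol (drim-7-en-11-ol; 1S,4aS,8aS), via C11 alkylborane 17 (not isolated)
Conditions: 9-BBN, THF, 0 °C → rt; NaOH, H2O2, H2O, 0 °C → rt
Reagents that add atoms: hydrogen peroxide, OO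
Why: In this hydroboration–oxidation, 9-BBN adds only to the 1,1-disubstituted terminus of the diene with boron at C11 and delivers hydrogen to C9 from the α face, opposite the axial C10 methyl group, which sets 9α-H with C11 equatorial; oxidation proceeds with retention.

Step 9
Reactants: 18 drimenol
Product: 19 11-bromodrim-7-ene
Conditions: CBr4, PPh3, CH2Cl2, 0 °C
Reagents that add atoms: carbon tetrabromide, BrC(Br)(Br)Br
Why: The Appel reaction displaces the alkoxyphosphonium group at primary C11 by bromide in an SN2 process under neutral conditions, which avoids homoallyl cation rearrangement and leaves C9 untouched.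

Step 10
Reactants: 20 3-methylbut-2-en-1-ol (prenol)
Product: 21 tert-butyl[(3-methylbut-2-en-1-yl)oxy]diphenylsilane
Conditions: t-BuPh2SiCl, imidazole, CH2Cl2, rt
Reagents that add atoms: tert-butyl(chloro)diphenylsilane, CC(C)(C)[Si](Cl)(c1ccccc1)c1ccccc1
Why: Standard silylation of a primary alcohol gives an ether that is stable to the oxidation, chlorination and organometallic steps that follow.

Step 11
Reactants: 21 prenyl silyl ether
Product: 22 (E)-4-[(tert-butyldiphenylsilyl)oxy]-2-methylbut-2-en-1-ol
Conditions: SeO2 (cat.), t-BuOOH, CH2Cl2, rt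
Reagents that add atoms: selenium dioxide, O=[Se]=O (catalytic oxygen carrier); tert-butyl hydroperoxide, CC(C)(C)OO (terminal oxygen source)
Why: Selenium dioxide allylic oxidation (ene reaction followed by [2,3]-sigmatropic shift) hydroxylates the (E)-methyl group of the trisubstituted olefin selectively, which fixes the E geometry of the future C13=C14 bond.

Step 12
Reactants: 22 (E)-allylic alcohol
Product: 23 (E)-tert-butyl[(4-chloro-3-methylbut-2-en-1-yl)oxy]diphenylsilane
Conditions: N-chlorosuccinimide, Me2S, CH2Cl2, −20 → 0 °C
Reagents that add atoms: N-chlorosuccinimide, ClN1C(=O)CCC1=O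
Why: Corey–Kim chlorination converts the primary allylic alcohol to the chloride by SN2 displacement of the alkoxysulfonium group, without allylic transposition or loss of olefin geometry.

Step 13
Reactants: 19 11-bromodrim-7-ene; 23 (E)-allylic chloride
Product: 25 (5S,9S,10S,13E)-15-[(tert-butyldiphenylsilyl)oxy]labda-7,13-diene, via drimenylmagnesium bromide 24 (not isolated)
Conditions: Mg, THF, 40 °C; then 23, Li2CuCl4 (cat.), THF, −30 → 0 °C, rapid addition
Reagents that add atoms: none
Why: Copper-catalysed Grignard cross-coupling (Kochi–Schlosser type) joins the primary alkylmagnesium reagent to the primary allylic chloride at its α carbon, because the diorganocuprate regime in THF at low temperature and the bulk of the nucleophile both disfavour γ attack; C9 and the 13E olefin are not affected.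

Step 14
Reactants: 25 labdadienyl silyl ether
Product: 26 (5S,9S,10S,13E)-labda-7,13-dien-15-ol
Conditions: n-Bu4NF, THF, 0 °C → rt
Reagents that add atoms: none
Why: Fluoride-induced desilylation frees the primary allylic alcohol under conditions to which the two trisubstituted olefins are inert.

Step 15
Reactants: 26 labda-7,13E-dien-15-ol (two equivalents); 27 malonyl dichloride
Product: 28 bis[(5S,9S,10S,13E)-labda-7,13-dien-15-yl] propanedioate (CNP0113044.1)
Conditions: malonyl dichloride (0.5 equiv), pyridine, CH2Cl2, 0 °C → rt
Reagents that add atoms: malonyl dichloride (27), O=C(Cl)CC(Cl)=O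
Why: Twofold acylation of the primary alcohol by the diacid chloride, with pyridine as acid scavenger, gives the symmetrical diester without touching any stereocentre or olefin.

**Compound list**

1 | (R)-(−)-carvone | CC1=CC[C@H](CC1=O)C(C)=C | starting material
2 | iodomethane | CI | starting material
3 | lithium dienolate of carvone | CC1=CC[C@@H](C(C)=C)C=C1O[Li] | intermediate
4 | (5R)-2,6-dimethyl-5-(prop-1-en-2-yl)cyclohex-2-en-1-one (6-methylcarvone, C6 epimers) | CC1=CC[C@@H](C(C)=C)C(C)C1=O | intermediate
5 | acrolein | C=CC=O | starting material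
6 | lithium enolate of 6-methylcarvone | CC1=CC[C@@H](C(C)=C)C(C)=C1O[Li] | intermediate
7 | (5S,6R)-6-(1-hydroxyprop-2-en-1-yl)-2,6-dimethyl-5-(prop-1-en-2-yl)cyclohex-2-en-1-one (carbinol epimers) | CC1=CC[C@@H](C(C)=C)[C@](C)(C(O)C=C)C1=O | intermediate
8 | (5S,6R)-2,6-dimethyl-6-(prop-2-enoyl)-5-(prop-1-en-2-yl)cyclohex-2-en-1-one | CC1=CC[C@@H](C(C)=C)[C@](C)(C(=O)C=C)C1=O | intermediate
9 | (4aS,8aR)-2,5,5,8a-tetramethyl-4a,5,6,7-tetrahydro-4H-naphthalene-1,8-dione (trans-fused, 5α-H, 10β-methyl) | CC1=CC[C@H]2C(C)(C)CCC(=O)[C@]2(C)C1=O | intermediate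
10 | C1 mono-tosylhydrazone of 9 | CC1=CC[C@H]2C(C)(C)CCC(=NNS(=O)(=O)c3ccc(C)cc3)[C@]2(C)C1=O | intermediate
11 | N-(1,3,2-benzodioxaborol-2-yl) C1 tosylhydrazide (C1 epimers) | CC1=CC[C@H]2C(C)(C)CCC(N(NS(=O)(=O)c3ccc(C)cc3)B3Oc4ccccc4O3)[C@]2(C)C1=O | intermediate
12 | C1 alkyldiazene (C1 epimers) | CC1=CC[C@H]2C(C)(C)CCC(N=N)[C@]2(C)C1=O | intermediate
13 | (4aS,8aS)-2,5,5,8a-tetramethyl-4a,5,6,7,8,8a-hexahydronaphthalen-1(4H)-one | CC1=CC[C@H]2C(C)(C)CCC[C@]2(C)C1=O | intermediate
14 | methyltriphenylphosphonium bromide | C[P+](c1ccccc1)(c1ccccc1)c1ccccc1.[Br-] | starting material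
15 | methylenetriphenylphosphorane | C=P(c1ccccc1)(c1ccccc1)c1ccccc1 | intermediate
16 | drima-7,9(11)-diene, (4aS,8aS)-2,5,5,8a-tetramethyl-1-methylidene-1,4,4a,5,6,7,8,8a-octahydronaphthalene | CC1=CC[C@H]2C(C)(C)CCC[C@]2(C)C1=C | intermediate
17 | 9-(drim-7-en-11-yl)-9-borabicyclo[3.3.1]nonane | CC1=CC[C@H]2C(C)(C)CCC[C@]2(C)[C@H]1CB1C2CCCC1CCC2 | intermediate
18 | drimenol, [(1S,4aS,8aS)-2,5,5,8a-tetramethyl-1,4,4a,5,6,7,8,8a-octahydronaphthalen-1-yl]methanol | CC1=CC[C@H]2C(C)(C)CCC[C@]2(C)[C@H]1CO | intermediate
19 | 11-bromodrim-7-ene | CC1=CC[C@H]2C(C)(C)CCC[C@]2(C)[C@H]1CBr | intermediate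
20 | 3-methylbut-2-en-1-ol (prenol) | CC(C)=CCO | starting material
21 | tert-butyl[(3-methylbut-2-en-1-yl)oxy]diphenylsilane | CC(C)=CCO[Si](c1ccccc1)(c1ccccc1)C(C)(C)C | intermediate
22 | (E)-4-[(tert-butyldiphenylsilyl)oxy]-2-methylbut-2-en-1-ol | OC/C(C)=C/CO[Si](c1ccccc1)(c1ccccc1)C(C)(C)C | intermediate
23 | (E)-tert-butyl[(4-chloro-3-methylbut-2-en-1-yl)oxy]diphenylsilane | ClC/C(C)=C/CO[Si](c1ccccc1)(c1ccccc1)C(C)(C)C | intermediate
24 | (drim-7-en-11-yl)magnesium bromide | CC1=CC[C@H]2C(C)(C)CCC[C@]2(C)[C@H]1C[Mg]Br | intermediate
25 | (5S,9S,10S,13E)-15-[(tert-butyldiphenylsilyl)oxy]labda-7,13-diene | CC1=CC[C@H]2C(C)(C)CCC[C@]2(C)[C@H]1CC/C(C)=C/CO[Si](c1ccccc1)(c1ccccc1)C(C)(C)C | intermediate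
26 | (5S,9S,10S,13E)-labda-7,13-dien-15-ol | CC1=CC[C@H]2C(C)(C)CCC[C@]2(C)[C@H]1CC/C(C)=C/CO | intermediate
27 | malonyl dichloride | O=C(Cl)CC(Cl)=O | starting material
28 | bis[(5S,9S,10S,13E)-labda-7,13-dien-15-yl] propanedioate | CC1=CC[C@H]2C(C)(C)CCC[C@]2(C)[C@H]1CC/C(C)=C/COC(=O)CC(=O)OC/C=C(\C)CC[C@H]1C(C)=CC[C@H]2C(C)(C)CCC[C@]12C | target

**Count and risks**

Total step count: 15. Longest linear sequence: 12 steps (steps 1–9, then 13–15); the C5 side-chain unit takes 3 steps (10–12).

Steps most likely to fail:

Step 4. What may go wrong is competing hydrogen-atom transfer to the vinyl ketone or its silane-mediated reduction and oligomerisation, or alcoholysis of the non-enolisable 1,3-diketone in the alcoholic medium, so that the C4 radical is not captured intramolecularly. The fallback generates the same tertiary radical by bromine-atom abstraction in an aprotic tin hydride chain. It sets out from 8: HBr in AcOH at 0 °C adds in the Markovnikov sense to the isopropenyl group and conjugatively to the vinyl ketone to give the dibromide F1. Brief treatment with Et3N in CH2Cl2 at 0 °C eliminates HBr only from the β-bromo ketone and gives the tertiary bromide F2 with the vinyl ketone restored. Slow addition of Bu3SnH with AIBN in benzene at 80 °C then effects the 6-endo Giese cyclisation, and the route is rejoined at 9.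

Step 6. What may go wrong is slow hydride delivery to the hindered C1 hydrazone next to quaternary C10, or diversion of the collapsing diazene by 1,2-shift of the neighbouring C9 acyl group or by elimination toward C2. The fallback removes the C1 oxygen through the enol triflate and sets out from 9, bypassing step 5 as well. KN(SiMe3)2 and PhNTf2 in THF at −78 °C deprotonate the only α-position (C2) and give the C1 enol triflate F3. Pd(OAc)2, PPh3, HCO2H and n-Bu3N in DMF at 60 °C reduce it to the Δ1,Δ7-dienone F4. Diimide, generated from 2-nitrobenzenesulfonyl hydrazide and Et3N in CH2Cl2 at rt, saturates the isolated cis-disubstituted C1=C2 bond and leaves the trisubstituted conjugated C7=C8 bond, so the route is rejoined at 13.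

Step 13. What may go wrong is Wurtz-type homocoupling or incomplete magnesium insertion with the hindered homoallylic bromide, or allylic transposition by γ attack in the copper-catalysed substitution. The fallback reverses the polarity of the C11–C12 bond formation and sets out from 23 and 19. PhSO2Na in DMF at rt converts 23 into the allylic sulfone F5. Its anion (n-BuLi, THF/DMPU, −78 °C) is alkylated at the sulfone-bearing carbon by 19 to give the C12 sulfone F6. Reductive desulfonylation with PdCl2(dppp) and LiBHEt3 in THF at 0 °C, which keeps the position and E geometry of the olefin, rejoins the route at 25.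

**Further compounds**

F1 | step 4 | 5-(2-bromopropan-2-yl)-6-(3-bromopropanoyl)-2,6-dimethylcyclohex-2-en-1-one (ring configuration as in 8) | CC1=CC[C@@H](C(C)(C)Br)[C@](C)(C(=O)CCBr)C1=O
F2 | step 4 | 5-(2-bromopropan-2-yl)-2,6-dimethyl-6-(prop-2-enoyl)cyclohex-2-en-1-one (ring configuration as in 8) | CC1=CC[C@@H](C(C)(C)Br)[C@](C)(C(=O)C=C)C1=O
F3 | step 6 | C1 enol trifluoromethanesulfonate of 9 (C1=C2, labdane numbering) | CC1=CC[C@H]2C(C)(C)CC=C(OS(=O)(=O)C(F)(F)F)[C@]2(C)C1=O
F4 | step 6 | trans-4,4,8,10-tetramethyl-octalin-1,7-dien-9-one (labdane numbering) | CC1=CC[C@H]2C(C)(C)CC=C[C@]2(C)C1=O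
F5 | step 13 | (E)-tert-butyl{[3-methyl-4-(phenylsulfonyl)but-2-en-1-yl]oxy}diphenylsilane | O=S(=O)(C/C(C)=C/CO[Si](c1ccccc1)(c1ccccc1)C(C)(C)C)c1ccccc1
F6 | step 13 | (5S,9S,10S,13E)-15-[(tert-butyldiphenylsilyl)oxy]-12-(phenylsulfonyl)labda-7,13-diene (C12 epimers) | CC1=CC[C@H]2C(C)(C)CCC[C@]2(C)[C@H]1CC(/C(C)=C/CO[Si](c1ccccc1)(c1ccccc1)C(C)(C)C)S(=O)(=O)c1ccccc1
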